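**Plan**
- Numbering: C1 carries the aryl group, C2 the acetoxymethyl group, C3 the formyl group, C4 is the vinylic CH, and C4a/C8a are shared with benzo ring A. Retrosynthetically the C3=C4 alkene is opened to a C4 carbinol, then ring B is cut at C1–C2 and C3–C4.
- These cuts are possible because C1 and C4 are both benzylic carbons on adjacent positions of ring A. They are therefore the termini of a hydroxy-ortho-quinodimethane (the photoenol of a 2-benzylbenzaldehyde), and C2–C3 with its CH2OAc and CHO groups is an (E)-4-acetoxybut-2-enal.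
- The 2-benzylbenzaldehyde is cut at its aryl–CH2 bond (Negishi coupling of two silyl-protected vanillin-derived arenes).
- Forward: the two arenes are joined through the CH2 bridge, ring B is closed in one photochemical (4+2) step, then water is removed across C3–C4 and the silyl ethers are cleaved.
- Stereochemistry: the trans C1/C2 relationship follows from the aryl-outside (E)-dienol, the endo formyl group and the (E)-enal. The absolute sense (1S,2R) comes from a titanium TADDOLate. The C3 and C4 centres made in the cycloaddition disappear on dehydration.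

Key step: step 8

Remark: TADDOL [trans-2,2-dimethyl-α,α,α′,α′-tetraphenyl-1,3-dioxolane-4,5-dimethanol] is used as the antipode that leads to the (1S,2R) series.

**Route**

Step 1
Reactants: 1 2-bromo-4-hydroxy-5-methoxybenzaldehyde (6-bromovanillin)
Product: 2 2-bromo-4-[(tert-butyldimethylsilyl)oxy]-5-methoxybenzaldehyde
Conditions: TBSCl, imidazole, DMF, 25 °C
Reagents that add atoms: tert-butyldimethylsilyl chloride (TBSCl), CC(C)(C)[Si](C)(C)Cl
Why: Imidazole-promoted O-silylation of the acidic para-formyl phenol should be fast and masks the phenol against the organozinc reagent and the titanium alkoxide used later.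

Step 2
Reactants: 3 vanillin (4-hydroxy-3-methoxybenzaldehyde)
Product: 4 4-[(tert-butyldimethylsilyl)oxy]-3-methoxybenzaldehyde
Conditions: TBSCl, imidazole, DMF, 25 °C
Reagents that add atoms: tert-butyldimethylsilyl chloride (TBSCl), CC(C)(C)[Si](C)(C)Cl
Why: The same phenol O-silylation applies, and starting at the aldehyde oxidation level avoids any competition from a benzylic hydroxyl.

Step 3
Reactants: 4 4-[(tert-butyldimethylsilyl)oxy]-3-methoxybenzaldehyde
Product: 5 {4-[(tert-butyldimethylsilyl)oxy]-3-methoxyphenyl}methanol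
Conditions: NaBH4, THF/MeOH, 0 °C
Reagents that add atoms: none
Why: Borohydride reduction of the aryl aldehyde to the benzylic alcohol is routine, and the aryl silyl ether should survive the short exposure at 0 °C.

Step 4
Reactants: 5 {4-[(tert-butyldimethylsilyl)oxy]-3-methoxyphenyl}methanol
Product: 6 tert-butyl[4-(chloromethyl)-2-methoxyphenoxy]dimethylsilane
Conditions: PPh3, N-chlorosuccinimide, THF, 0 → 25 °C
Reagents that add atoms: N-chlorosuccinimide, O=C1CCC(=O)N1Cl
Why: Appel-type chlorination (alkoxyphosphonium formation, then displacement by chloride) converts the primary benzylic alcohol under neutral conditions that leave the silyl ether intact.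

Step 5
Reactants: 6 tert-butyl[4-(chloromethyl)-2-methoxyphenoxy]dimethylsilane; 2 2-bromo-4-[(tert-butyldimethylsilyl)oxy]-5-methoxybenzaldehyde
Product: 8 4-[(tert-butyldimethylsilyl)oxy]-2-{4-[(tert-butyldimethylsilyl)oxy]-3-methoxybenzyl}-5-methoxybenzaldehyde, via benzylzinc chloride 7 (not isolated)
Conditions: Zn dust, LiCl, THF, 25 °C; then 2, Pd(OAc)2 (2 mol %), SPhos (4 mol %), THF, 25 °C
Reagents that add atoms: none
Why: LiCl-assisted zinc insertion into the benzylic C–Cl bond followed by Negishi cross-coupling (oxidative addition of the aryl bromide to zerovalent palladium formed in situ, transmetalation, reductive elimination) should form the aryl–CH2 bond, since benzylzinc halides add only slowly to an electron-rich aryl aldehyde at 25 °C.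

Step 6
Reactants: 9 (Z)-but-2-ene-1,4-diol
Product: 10 (Z)-4-hydroxybut-2-en-1-yl acetate
Conditions: 9 (3 equiv), Ac2O (1 equiv), Et3N, DMAP (cat.), THF/CH2Cl2, 0 °C
Reagents that add atoms: acetic anhydride, CC(=O)OC(C)=O
Why: Statistical mono-O-acylation of the symmetric diol is biased towards the monoacetate by the excess of diol, which is removed in the aqueous wash.

Step 7
Reactants: 10 (Z)-4-hydroxybut-2-en-1-yl acetate
Product: 12 (E)-4-oxobut-2-en-1-yl acetate, via (Z)-4-oxobut-2-en-1-yl acetate 11 (not isolated)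
Conditions: (C5H5NH)[CrO3Cl] (pyridinium chlorochromate), Celite, CH2Cl2, 25 °C
Reagents that add atoms: none
Why: Oxidation of the primary allylic alcohol by hexavalent chromium gives the (Z)-enal, which should equilibrate in the mildly acidic medium to the more stable (E)-enal, as is usual for 4-oxygenated (Z)-but-2-enals.

Step 8
Reactants: 8 4-[(tert-butyldimethylsilyl)oxy]-2-{4-[(tert-butyldimethylsilyl)oxy]-3-methoxybenzyl}-5-methoxybenzaldehyde; 12 (E)-4-oxobut-2-en-1-yl acetate
Product: 14 [(1S,2R,3S,4S)-7-[(tert-butyldimethylsilyl)oxy]-1-{4-[(tert-butyldimethylsilyl)oxy]-3-methoxyphenyl}-3-formyl-4-hydroxy-6-methoxy-1,2,3,4-tetrahydronaphthalen-2-yl]methyl acetate, via photodienol 13 (not isolated)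
Conditions: Ti(Oi-Pr)4 (1.1 equiv), TADDOL (1.2 equiv, the antipode that leads to 14), toluene, 25 °C; then 8, 12 (3 equiv), hν 365 nm, degassed, 0 °C
Reagents that add atoms: none
Why: Excitation of the formyl group of 8 (n→π*, 365 nm) and 1,5-hydrogen transfer from the doubly benzylic CH2 give the (E,E)-hydroxy-ortho-quinodimethane 13 with OH and aryl both outside, held as a titanium dienolate on Ti(TADDOLate)(Oi-Pr)2 together with the carbonyl oxygen of 12. The closest known reaction type is the Ti(Oi-Pr)4-mediated photoenolization/Diels–Alder reaction of 2-alkylbenzaldehydes with α,β-unsaturated carbonyl compounds, including its TADDOLate-controlled enantioselective form, applied here to a 2-benzyl substrate and an acyclic β-substituted enal. Ring B closes by an intermolecular, concerted, suprafacial (4+2) cycloaddition that forms C1–C2 and C3–C4, the formyl-bearing carbon joining the carbinol carbon as dictated by the titanium bridge and the polarisation of the 1-oxygenated diene. C1 and C4 are set cis by the outside/outside dienol geometry, C3 by the endo position of the titanium-bound formyl group (cis to OH and aryl), and C2 by the (E)-geometry of 12, which places CH2OAc trans to CHO and hence trans to the C1 aryl group. The absolute configuration (1S,2R,3S,4S) rests on the TADDOLate aryl groups shielding one face of the bound dienol. The step needs regio-, endo- and facial selectivity and retention of the enal geometry; the titanium chelate should secure the first three, and an excess of 12 with short irradiation at 365 nm, where 12 absorbs only weakly, should limit E/Z scrambling.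

Step 9
Reactants: 14 [(1S,2R,3S,4S)-7-[(tert-butyldimethylsilyl)oxy]-1-{4-[(tert-butyldimethylsilyl)oxy]-3-methoxyphenyl}-3-formyl-4-hydroxy-6-methoxy-1,2,3,4-tetrahydronaphthalen-2-yl]methyl acetate
Product: 16 [(1S,2R)-7-[(tert-butyldimethylsilyl)oxy]-1-{4-[(tert-butyldimethylsilyl)oxy]-3-methoxyphenyl}-3-formyl-6-methoxy-1,2-dihydronaphthalen-2-yl]methyl acetate, via C4 mesylate 15 (not isolated)
Conditions: MsCl, Et3N, CH2Cl2, −20 → 0 °C
Reagents that add atoms: none
Why: O-Sulfonylation of the benzylic C4 hydroxyl followed by E1cB elimination (Et3N removes the acidic C3–H next to the formyl group, which is anti to the leaving group) should give the ring-A-conjugated enal without touching C1 or C2.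

Step 10
Reactants: 16 [(1S,2R)-7-[(tert-butyldimethylsilyl)oxy]-1-{4-[(tert-butyldimethylsilyl)oxy]-3-methoxyphenyl}-3-formyl-6-methoxy-1,2-dihydronaphthalen-2-yl]methyl acetate
Product: 17 [(1S,2R)-3-formyl-7-hydroxy-1-(4-hydroxy-3-methoxyphenyl)-6-methoxy-1,2-dihydronaphthalen-2-yl]methyl acetate (CNP0549177.1)
Conditions: HF·pyridine, pyridine, THF, 0 → 25 °C
Reagents that add atoms: none
Why: Fluoride-mediated cleavage of both aryl silyl ethers under buffered, non-basic conditions should spare the acetate and the enal and avoid γ-deprotonation at C2.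

**Compound list**

1 | 2-bromo-4-hydroxy-5-methoxybenzaldehyde (6-bromovanillin) | O=Cc1cc(OC)c(O)cc1Br | starting material
2 | 2-bromo-4-[(tert-butyldimethylsilyl)oxy]-5-methoxybenzaldehyde | O=Cc1cc(OC)c(O[Si](C)(C)C(C)(C)C)cc1Br | intermediate
3 | vanillin (4-hydroxy-3-methoxybenzaldehyde) | O=Cc1ccc(O)c(OC)c1 | starting material
4 | 4-[(tert-butyldimethylsilyl)oxy]-3-methoxybenzaldehyde | O=Cc1ccc(O[Si](C)(C)C(C)(C)C)c(OC)c1 | intermediate
5 | {4-[(tert-butyldimethylsilyl)oxy]-3-methoxyphenyl}methanol | OCc1ccc(O[Si](C)(C)C(C)(C)C)c(OC)c1 | intermediate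
6 | tert-butyl[4-(chloromethyl)-2-methoxyphenoxy]dimethylsilane | ClCc1ccc(O[Si](C)(C)C(C)(C)C)c(OC)c1 | intermediate
7 | {4-[(tert-butyldimethylsilyl)oxy]-3-methoxybenzyl}zinc chloride (LiCl-solvated THF solution, not isolated) | Cl[Zn]Cc1ccc(O[Si](C)(C)C(C)(C)C)c(OC)c1 | intermediate
8 | 4-[(tert-butyldimethylsilyl)oxy]-2-{4-[(tert-butyldimethylsilyl)oxy]-3-methoxybenzyl}-5-methoxybenzaldehyde | O=Cc1cc(OC)c(O[Si](C)(C)C(C)(C)C)cc1Cc1ccc(O[Si](C)(C)C(C)(C)C)c(OC)c1 | intermediate
9 | (Z)-but-2-ene-1,4-diol | OC/C=C\CO | starting material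
10 | (Z)-4-hydroxybut-2-en-1-yl acetate | CC(=O)OC/C=C\CO | intermediate
11 | (Z)-4-oxobut-2-en-1-yl acetate (not isolated) | CC(=O)OC/C=C\C=O | intermediate
12 | (E)-4-oxobut-2-en-1-yl acetate | CC(=O)OC/C=C/C=O | intermediate
13 | (E)-{(6E)-4-[(tert-butyldimethylsilyl)oxy]-6-{4-[(tert-butyldimethylsilyl)oxy]-3-methoxybenzylidene}-3-methoxycyclohexa-2,4-dien-1-ylidene}methanol, the (E,E)-hydroxy-ortho-quinodimethane of 8 (titanium-bound, not isolated) | O/C=C1\C=C(OC)C(O[Si](C)(C)C(C)(C)C)=C/C1=C\c1ccc(O[Si](C)(C)C(C)(C)C)c(OC)c1 | intermediate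
14 | [(1S,2R,3S,4S)-7-[(tert-butyldimethylsilyl)oxy]-1-{4-[(tert-butyldimethylsilyl)oxy]-3-methoxyphenyl}-3-formyl-4-hydroxy-6-methoxy-1,2,3,4-tetrahydronaphthalen-2-yl]methyl acetate (aryl, formyl and hydroxyl cis; acetoxymethyl trans to them) | COc1cc([C@H]2c3cc(O[Si](C)(C)C(C)(C)C)c(OC)cc3[C@@H](O)[C@@H](C=O)[C@@H]2COC(C)=O)ccc1O[Si](C)(C)C(C)(C)C | intermediate
15 | [(1S,2R,3S,4S)-7-[(tert-butyldimethylsilyl)oxy]-1-{4-[(tert-butyldimethylsilyl)oxy]-3-methoxyphenyl}-3-formyl-4-(methanesulfonyloxy)-6-methoxy-1,2,3,4-tetrahydronaphthalen-2-yl]methyl acetate (not isolated) | COc1cc([C@H]2c3cc(O[Si](C)(C)C(C)(C)C)c(OC)cc3[C@@H](OS(C)(=O)=O)[C@@H](C=O)[C@@H]2COC(C)=O)ccc1O[Si](C)(C)C(C)(C)C | intermediate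
16 | [(1S,2R)-7-[(tert-butyldimethylsilyl)oxy]-1-{4-[(tert-butyldimethylsilyl)oxy]-3-methoxyphenyl}-3-formyl-6-methoxy-1,2-dihydronaphthalen-2-yl]methyl acetate | COc1cc([C@H]2c3cc(O[Si](C)(C)C(C)(C)C)c(OC)cc3C=C(C=O)[C@@H]2COC(C)=O)ccc1O[Si](C)(C)C(C)(C)C | intermediate
17 | [(1S,2R)-3-formyl-7-hydroxy-1-(4-hydroxy-3-methoxyphenyl)-6-methoxy-1,2-dihydronaphthalen-2-yl]methyl acetate (CNP0549177.1) | COc1cc([C@H]2c3cc(O)c(OC)cc3C=C(C=O)[C@@H]2COC(C)=O)ccc1O | target

**Totals**

Total step count: 10.
Longest linear sequence: 7 steps (3 → 4 → 5 → 6 → 8 → 14 → 16 → 17; steps 2, 3, 4, 5, 8, 9, 10).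

**Steps most likely to fail**

Step 8. The titanium TADDOLate may discriminate poorly between the two faces of the bound dienol, and 12 may partly lose its E-geometry under irradiation, so enantiomeric and diastereomeric purity could be eroded. Fallback: starting again from 8 and 12, the cycloaddition is run with Ti(Oi-Pr)4 alone, which should still enforce the endo, aryl-outside pathway. This gives 14 as a racemate, that is together with its mirror image, the (1R,2S,3R,4R)-adduct F1. The mixture is carried through the conditions of step 9, in which the enantiomeric C4 mesylate F2 accompanies 15, to the racemic dihydronaphthalene, that is 16 plus the (1R,2S)-enal F3. This robust compound with only two stereocentres is resolved by preparative chromatography on a chiral stationary phase (amylose tris(3,5-dimethylphenylcarbamate)), and the route is rejoined at 16.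

Step 5. The benzylzinc reagent may add to the free formyl group of 2 or 8, and 7 may homocouple, both at the expense of cross-coupling. Fallback: setting out from 2, the aldehyde is masked (HC(OMe)3, MeOH, PPTS, 25 °C) as the dimethyl acetal [5-bromo-4-(dimethoxymethyl)-2-methoxyphenoxy](tert-butyl)dimethylsilane F4. Negishi coupling of F4 with 7 under the catalyst system of step 5 should give the dimethyl acetal of the diarylmethane aldehyde F5. Mild hydrolysis (PPTS, acetone/H2O, 25 °C) returns to the route at 8.

Step 9. Under base, retro-aldol opening of the β-hydroxy aldehyde may precede sulfonylation, or the product enal may be deprotonated at C2 with loss of acetate and aromatisation. Fallback: setting out from 14, the order of events is reversed and water is removed on the acid side. HF·pyridine (THF, 0 → 25 °C) first cleaves both silyl ethers to give the free bisphenol hydroxy aldehyde F6. Its C4 hydroxyl is now para to a free phenol on ring A, so under mild acid (PPTS, MeCN, 40 °C) it should ionise through a para-quinone methide/benzylic cation that loses the C3 proton. The route is rejoined at 17.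

**Further compounds**

F1 | step 8 | [(1R,2S,3R,4R)-7-[(tert-butyldimethylsilyl)oxy]-1-{4-[(tert-butyldimethylsilyl)oxy]-3-methoxyphenyl}-3-formyl-4-hydroxy-6-methoxy-1,2,3,4-tetrahydronaphthalen-2-yl]methyl acetate (enantiomer of 14) | COc1cc([C@@H]2c3cc(O[Si](C)(C)C(C)(C)C)c(OC)cc3[C@H](O)[C@H](C=O)[C@H]2COC(C)=O)ccc1O[Si](C)(C)C(C)(C)C
F2 | step 8 | [(1R,2S,3R,4R)-7-[(tert-butyldimethylsilyl)oxy]-1-{4-[(tert-butyldimethylsilyl)oxy]-3-methoxyphenyl}-3-formyl-4-(methanesulfonyloxy)-6-methoxy-1,2,3,4-tetrahydronaphthalen-2-yl]methyl acetate (enantiomer of 15) | COc1cc([C@@H]2c3cc(O[Si](C)(C)C(C)(C)C)c(OC)cc3[C@H](OS(C)(=O)=O)[C@H](C=O)[C@H]2COC(C)=O)ccc1O[Si](C)(C)C(C)(C)C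
F3 | step 8 | [(1R,2S)-7-[(tert-butyldimethylsilyl)oxy]-1-{4-[(tert-butyldimethylsilyl)oxy]-3-methoxyphenyl}-3-formyl-6-methoxy-1,2-dihydronaphthalen-2-yl]methyl acetate (enantiomer of 16) | COc1cc([C@@H]2c3cc(O[Si](C)(C)C(C)(C)C)c(OC)cc3C=C(C=O)[C@H]2COC(C)=O)ccc1O[Si](C)(C)C(C)(C)C
F4 | step 5 | [5-bromo-4-(dimethoxymethyl)-2-methoxyphenoxy](tert-butyl)dimethylsilane | COC(OC)c1cc(OC)c(O[Si](C)(C)C(C)(C)C)cc1Br
F5 | step 5 | tert-butyl{4-(dimethoxymethyl)-5-{4-[(tert-butyldimethylsilyl)oxy]-3-methoxybenzyl}-2-methoxyphenoxy}dimethylsilane (dimethyl acetal of 8) | COC(OC)c1cc(OC)c(O[Si](C)(C)C(C)(C)C)cc1Cc1ccc(O[Si](C)(C)C(C)(C)C)c(OC)c1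
F6 | step 9 | [(1S,2R,3S,4S)-3-formyl-4,7-dihydroxy-1-(4-hydroxy-3-methoxyphenyl)-6-methoxy-1,2,3,4-tetrahydronaphthalen-2-yl]methyl acetate | COc1cc([C@H]2c3cc(O)c(OC)cc3[C@@H](O)[C@@H](C=O)[C@@H]2COC(C)=O)ccc1O
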